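The starting material in these flasks has two exits: the main step turns it into target, and the side step joins it to a target already made.

| flask | starting material | second substrate | free catalyst | remark | time |
|---|---|---|---|---|---|
| grey | 0.40 M | 0.40 M | 20 mM | run made earlier |  |
| blue | 0.27 M | 0.40 M | 20 mM | run made earlier |  |
| red | 0.60 M | 0.40 M | 20 mM | run made earlier |  |
| maple | 0.40 M (fed, over 6.00 min) | 0.400 M | 20 mM | a stirred flask in which starting material is dosed at a steady rate over 6.00 min without added volume, worked up at 12 min | 12 min |
| larch | 0.40 M | 0.400 M | 20 mM | plug flow through a tube for 12 min, no back-mixing | 12 min |
| birch | 0.40 M | 0.400 M | 20 mM | everything together in a closed stirred flask, run for 12 min | 12 min |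
| elm | 0.40 M | 0.400 M | 20 mM | a single well-mixed tank run continuously and read at steady state, 12 min in it on average |  |

- grey (time / min: target / %, side product / %): 0.833: 29.9, 1.8; 2.50: 64.1, 11.6; 4.00: 76.4, 15.9; 6.00: 81.0, 17.5; 10.0: 82.6, 16.8; 12.0: 83.0, 16.8
- blue (time / min: target / %, side product / %): 0.500: 18.4, 0.5; 1.00: 34.5, 2.2; 1.50: 46.0, 4.2; 2.50: 65.3, 8.4; 4.00: 80.1, 10.7; 8.00: 86.8, 12.2
- red (time / min: target / %, side product / %): 1.33: 40.3, 8.1; 2.50: 59.2, 16.5; 4.00: 71.7, 22.0; 5.00: 73.6, 23.3; 6.00: 74.7, 25.1; 8.00: 75.7, 23.8

(standard deviation of a reading: 0.5 percentage points)

- in percentages every species weighs as the starting material in it: one side product counts as two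
- the stated concentrations are those of everything mixed, before any reaction; amounts are the same in each set-up
- the feed brings no volume worth counting
- the earlier runs were made in a closed, stirred flask

* the set-up with the highest share of target in all that became target or side product, at the outlet or at the end ("none" if the first two lie within 2 percentage points) (maple / larch / birch / elm / none)
* share of target in all that became target or side product, at the outlet or at the end, maple
* share of target in all that became target or side product, at the outlet or at the end, larch
* share of target in all that became target or side product, at the outlet or at the end, birch
* share of target in all that became target or side product, at the outlet or at the end, elm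

I build the flask one process at a time. With the main step by itself, the share of target is 100%.

Now I add the side step. I take the rates of both routes as proportional to starting material, as an assumption. The ratio of side rate to main rate at one moment is then a factor times the target concentration. I call this factor the selectivity factor. With a constant factor, a closed flask, a tube and dosing all give the same share once the reaction is complete, and birch repeats the grey charge, whose last readings sum to 99.8%, so that share reads 83.2%.

The third step is the drift. Between readings of the red run, I count side events as half the side-product gain, count main events as the target gain plus those side events, and divide the first count by the second and by the mean target. From the start to 1.33 min this reads 0.755 M⁻¹. From 2.50 min to 4.00 min it reads 0.459 M⁻¹, the late selectivity factor, which is lower.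

I carry these red readings over to the charge of 0.40 M as an assumption. Birch makes its target across both periods, so I give it the mean, 0.607 M⁻¹. Maple's dose runs on to 6.00 min, past the 4.00 min at which the late reading ends, so as an estimate I give it the late factor. Scaling grey's side share by that ratio, my reckoning for maple is 87.3%, and larch stays with birch. In elm, a side event costs one target and adds two to the side column, so the share is (1−f)/(1+f), where f is the factor times target. Guessing target near 0.7 of the charge and using the late factor, my reckoning for elm is 77.2%. In my reckoning maple therefore leads larch and birch by 4.1 percentage points, more than the margin of 2 points, so my answer for the best is maple.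

The forecast gave 83.2% for maple, 83.2% for larch, 83.2% for birch, 74.8% for elm and none as best: "Batch, plug flow and dosing without volume therefore give the same result".

The flask gives 85.9% for maple, 82.4% for larch, 82.4% for birch and 77.8% for elm, so the best is maple.

    catalyst intermediate B → free catalyst + second product (k = 0.226 s⁻¹)
    starting material + free catalyst ⇌ catalyst intermediate A (K = 7.67 M⁻¹, k = 0.718 M⁻¹ s⁻¹)
    catalyst intermediate A → free catalyst + target (k = 8.45 s⁻¹)
    second substrate + free catalyst ⇌ catalyst intermediate B (K = 4.70 M⁻¹, k = 1.66 M⁻¹ s⁻¹)
    starting material + target → side product (k = 0.00555 M⁻¹ s⁻¹)

In birch, with the other concentrations held at their charge, the forward path of second substrate onto free catalyst has a half-life of 0.35 min, shorter than the 0.80 min of starting material onto free catalyst. By its path to free catalyst and second product, catalyst intermediate B has a half-life of 0.051 min. Scaled back from birch, maple's side share corresponds to a factor of 0.486 M⁻¹, against the 0.459 M⁻¹ read from the red run. With maple's dose going in over three tenths of the run, its share is 84.9%, which corresponds to 0.521 M⁻¹.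

The runs were computed on assumed constants; noise was put on by code.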